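## Retrosynthetic overview
1. Lactone ring (closed last): the C3–O bond is made directly from the benzylic CH2 and the free CO2H of the fully elaborated 2-alkyl-4,6-dimethoxybenzoic acid. A ligand-controlled copper radical-relay C–H lactonisation does this and sets 3S. It is the laboratory version of the fungal benzylic hydroxylation/lactonisation.
2. Side chain: cross-metathesis of a decenyl arene with (S)-6-oxohept-1-en-3-yl acetate, then one hydrogenation that saturates the alkene and frees the acid from its benzyl ester.
3. Benzene ring (closed first): C2–C7 aldol aromatisation of a free tetraketide acid. The acid is unmasked from triacetic acid lactone that has been acylated with methyl undec-10-enoate.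
4. 10'R carbinol: lipase resolution of the vinyl carbinol made from 4-oxopentanal (ozonolysis of 6-methylhept-5-en-2-one). The enzyme also installs the acetate.
5. Order of ring formation: benzene ring, then lactone ring.

Assumption: the sense of induction of the copper/bisoxazoline lactonisation in step 9 cannot be predicted with certainty. Both ligand enantiomers are commercial. The route is written with tBu-Box, 2,2'-(propane-2,2-diyl)bis(4-tert-butyl-4,5-dihydro-1,3-oxazole), as the enantiomer that gives 3S, and the first run shows which one that is.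

## Route

Step 1
Reactants: 1 4-hydroxy-6-methyl-2H-pyran-2-one (triacetic acid lactone, 2.2 equiv); 2 methyl undec-10-enoate (1.0 equiv)
Product: 4 4-hydroxy-6-(2-oxododec-11-en-1-yl)-2H-pyran-2-one, via dilithiated pyrone 3 (not isolated)
Conditions: LDA (4.5 equiv, commercial solution), THF–DMPU, −78 to −20 °C; then 2, −78 °C to rt; 1 M HCl
Reagents that add atoms: none
Why: Claisen-type C-acylation of an O,C-dianion, in which the last-formed 6-CH2 carbanion is the most nucleophilic site and the extra equivalent of dianion deprotonates the product so that it is not attacked again, giving a lactone-masked tetraketide.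

Step 2
Reactants: 4 4-hydroxy-6-(2-oxododec-11-en-1-yl)-2H-pyran-2-one
Product: 6 2-(dec-9-en-1-yl)-4,6-dihydroxybenzoic acid, via 3,5,7-trioxoheptadec-16-enoic acid 5 (not isolated)
Conditions: KOH (6 equiv), degassed H2O–THF, 0 °C to rt, 16 h; then 1 M HCl to pH 2, 0 °C
Reagents that add atoms: potassium hydroxide, [K+].[OH-]
Why: Biomimetic polyketide aldol cyclisation (orsellinic-acid folding), in which hydroxide opens the pyranone to the triketo carboxylate, the non-electrophilic carboxylate shuts off the Claisen mode, and only the C2-to-C7 aldol addition, dehydration and enolisation to the resorcylic acid remain.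

Step 3
Reactants: 6 2-(dec-9-en-1-yl)-4,6-dihydroxybenzoic acid
Product: 8 benzyl 2-(dec-9-en-1-yl)-4,6-dimethoxybenzoate, via benzyl 2-(dec-9-en-1-yl)-4,6-dihydroxybenzoate 7 (not isolated)
Conditions: BnBr (1.05 equiv), KHCO3 (1.2 equiv), DMF, rt; then K2CO3 (4 equiv), MeI (5 equiv), 45 °C, same flask
Reagents that add atoms: benzyl bromide, BrCc1ccccc1; iodomethane, CI
Why: Sequential SN2 O-alkylations (carboxylate alkylation, then Williamson ether synthesis), in which hydrogencarbonate ionises only the CO2H so that BnBr gives the ester, and carbonate then ionises both phenols for methylation.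

Step 4
Reactants: 9 6-methylhept-5-en-2-one
Product: 11 4-oxopentanal, via secondary ozonide 10 (not isolated)
Conditions: O3, CH2Cl2, −78 °C; then Me2S (3 equiv), −78 °C to rt
Reagents that add atoms: ozone, [O-][O+]=O
Why: Criegee ozonolysis with reductive work-up cleaves the only C=C bond and leaves the methyl ketone untouched.

Step 5
Reactants: 11 4-oxopentanal
Product: 12 rac-5-hydroxyhept-6-en-2-one
Conditions: CH2=CHMgBr (1.0 equiv, slow addition), THF, −78 °C; sat. aq NH4Cl
Reagents that add atoms: vinylmagnesium bromide, C=C[Mg]Br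
Why: Chemoselective Grignard 1,2-addition, since at −78 °C with one equivalent the aldehyde reacts far faster than the methyl ketone; the carbinol is racemic and is resolved in the next step.

Step 6
Reactants: 12 rac-5-hydroxyhept-6-en-2-one
Product: 13 (3S)-6-oxohept-1-en-3-yl acetate
Conditions: immobilised Candida antarctica lipase B, vinyl acetate (3 equiv), MTBE, 30 °C, stopped at about 45 % conversion
Reagents that add atoms: vinyl acetate, C=COC(C)=O
Why: Lipase-catalysed kinetic resolution by irreversible transesterification (Kazlauskas rule), in which the enantiomer with vinyl in the small pocket and the oxobutyl chain in the large pocket is acylated; this is S here because vinyl outranks the alkyl chain, so the enzyme sets the carbinol centre and installs the target's acetate in one operation (at most 50 % yield).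

Step 7
Reactants: 8 benzyl 2-(dec-9-en-1-yl)-4,6-dimethoxybenzoate (1 equiv); 13 (3S)-6-oxohept-1-en-3-yl acetate (2 equiv)
Product: 14 benzyl 2-[(9E,11S)-11-acetoxy-14-oxopentadec-9-en-1-yl]-4,6-dimethoxybenzoate
Conditions: second-generation Grubbs catalyst (5 mol %), 1,4-benzoquinone (10 mol %), CH2Cl2, 40 °C
Reagents that add atoms: none
Why: Olefin cross-metathesis, in which the unhindered terminal alkene of 8 homodimerises fast and reversibly while the secondary allylic acetate 13 does so slowly, so excess 13 drives selective cross-coupling with loss of ethylene (E favoured, geometry irrelevant) and the allylic stereocentre is not touched.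

Step 8
Reactants: 14 benzyl 2-[(9E,11S)-11-acetoxy-14-oxopentadec-9-en-1-yl]-4,6-dimethoxybenzoate
Product: 15 2-[(11R)-11-acetoxy-14-oxopentadecyl]-4,6-dimethoxybenzoic acid
Conditions: H2 (1 atm), 10 % Pd/C, EtOAc, rt
Reagents that add atoms: none
Why: Heterogeneous catalytic hydrogenation with concurrent benzyl ester hydrogenolysis saturates the alkene and frees the acid in one operation; the carbinol centre is unchanged in space, and its descriptor goes from S to R only because the ranking of its two carbon chains swaps once the alkene is gone.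

Step 9
Reactants: 15 2-[(11R)-11-acetoxy-14-oxopentadecyl]-4,6-dimethoxybenzoic acid
Product: 17 (3S)-3-[(10R)-10-acetoxy-13-oxotetradecyl]-5,7-dimethoxy-2-benzofuran-1(3H)-one, via benzylic radical 16 (not isolated)
Conditions: Cu(MeCN)4PF6 (10 mol %), tBu-Box (12 mol %, whichever enantiomer leads to 3S), NFSI (1.5 equiv), Li2CO3 (1.5 equiv), PhCl, 30 °C, N2
Reagents that add atoms: none
Why: Proposed new method: monovalent copper reduces NFSI to a divalent copper fluoride and the (PhSO2)2N radical, which abstracts the weakest and most hydridic C–H (the only benzylic CH2, since the ketone α-C–H, the AcO–C–H and the chain CH2 groups are polarity-mismatched or about 10 kcal/mol stronger) to give radical 16; the substrate's own carboxylate sits on the bisoxazoline-bound divalent copper, so radical capture closes a six-membered trivalent-copper chelate whose C–O reductive elimination forms the lactone and sets C3 under ligand control (the tert-butyl groups tell the H face from the alkyl face, and the remote 10' centre has no influence), and because both OMe groups are meta to the radical carbon the free benzylic cation that would erase selectivity is disfavoured; the closest known reaction types are the copper/bisoxazoline radical-relay enantioselective benzylic C–H cyanation with NFSI, the racemic copper-catalysed benzylic C–H lactonisation of 2-alkylbenzoic acids, and the copper/tBu-Box enantioselective radical oxyfunctionalisation of alkenoic acids that closes lactones by the same benzylic radical/copper carboxylate C–O coupling.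

## Compound list
1 | 4-hydroxy-6-methyl-2H-pyran-2-one (triacetic acid lactone) | CC1=CC(O)=CC(=O)O1 | starting material
2 | methyl undec-10-enoate | C=CCCCCCCCCC(=O)OC | starting material
3 | dilithiated pyrone (O,C-dianion of 1) | [Li+].[Li+].[CH2-]C1=CC([O-])=CC(=O)O1 | intermediate (not isolated)
4 | 4-hydroxy-6-(2-oxododec-11-en-1-yl)-2H-pyran-2-one | C=CCCCCCCCCC(=O)CC1=CC(O)=CC(=O)O1 | intermediate
5 | 3,5,7-trioxoheptadec-16-enoic acid (present as its potassium salt) | C=CCCCCCCCCC(=O)CC(=O)CC(=O)CC(=O)O | intermediate (not isolated)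
6 | 2-(dec-9-en-1-yl)-4,6-dihydroxybenzoic acid | C=CCCCCCCCCc1cc(O)cc(O)c1C(=O)O | intermediate
7 | benzyl 2-(dec-9-en-1-yl)-4,6-dihydroxybenzoate | C=CCCCCCCCCc1cc(O)cc(O)c1C(=O)OCc1ccccc1 | intermediate (not isolated)
8 | benzyl 2-(dec-9-en-1-yl)-4,6-dimethoxybenzoate | C=CCCCCCCCCc1cc(OC)cc(OC)c1C(=O)OCc1ccccc1 | intermediate
9 | 6-methylhept-5-en-2-one | CC(C)=CCCC(C)=O | starting material
10 | secondary ozonide, 4-(5,5-dimethyl-1,2,4-trioxolan-3-yl)butan-2-one | CC(=O)CCC1OOC(C)(C)O1 | intermediate (not isolated)
11 | 4-oxopentanal | CC(=O)CCC=O | intermediate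
12 | rac-5-hydroxyhept-6-en-2-one | C=CC(O)CCC(C)=O | intermediate
13 | (3S)-6-oxohept-1-en-3-yl acetate | C=C[C@H](CCC(C)=O)OC(C)=O | intermediate
14 | benzyl 2-[(9E,11S)-11-acetoxy-14-oxopentadec-9-en-1-yl]-4,6-dimethoxybenzoate | COc1cc(OC)c(C(=O)OCc2ccccc2)c(CCCCCCCC/C=C/[C@H](CCC(C)=O)OC(C)=O)c1 | intermediate
15 | 2-[(11R)-11-acetoxy-14-oxopentadecyl]-4,6-dimethoxybenzoic acid | COc1cc(OC)c(C(=O)O)c(CCCCCCCCCC[C@H](CCC(C)=O)OC(C)=O)c1 | intermediate
16 | benzylic radical of 15 | COc1cc(OC)c(C(=O)O)c([CH]CCCCCCCCC[C@H](CCC(C)=O)OC(C)=O)c1 | intermediate (not isolated)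
17 | (3S)-3-[(10R)-10-acetoxy-13-oxotetradecyl]-5,7-dimethoxy-2-benzofuran-1(3H)-one | COc1cc(OC)c2c(c1)[C@H](CCCCCCCCC[C@H](CCC(C)=O)OC(C)=O)OC2=O | target

## Step count and risks
Total steps: 9. Longest linear sequence: 6 (steps 1, 2, 3, 7, 8, 9; the sequence 4, 5, 6, 7, 8, 9 is equally long).

**Step 9** is the most likely to fail. The imidyl radical may add to the electron-rich ring. Fluorine-atom transfer from NFSI to 16, followed by unselective substitution, would erode the ratio at C3. The catalyst may also pool as divalent copper.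

The fallback sets out from 15 and passes through the ketone oxidation level instead of coupling C and O directly. Exhaustive aerobic benzylic oxidation (N-hydroxyphthalimide 20 mol %, Co(OAc)2 2 mol %, O2, MeCN, 70 °C) oxidises any phthalide formed on the way further at its C3–H. It gives 2-[(11R)-11-acetoxy-14-oxopentadecanoyl]-4,6-dimethoxybenzoic acid F1, which is in equilibrium with its 3-hydroxyphthalide ring tautomer.

Noyori asymmetric transfer hydrogenation with RuCl(p-cymene)[(S,S)-TsDPEN] in HCO2H/Et3N 5:2 at 30 °C reduces the aryl ketone much faster than the dialkyl ketone. The product is 2-[(1S,11R)-11-acetoxy-1-hydroxy-14-oxopentadecyl]-4,6-dimethoxybenzoic acid F2. This lactonises on work-up, and the fallback comes back to the route at 17.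

**Step 2** is second. Retro-Claisen cleavage in base, or decarboxylation to the 5-alkylresorcinol on acidification, can take the material.

The fallback sets out from 2 and keeps the same aldol aromatisation, but releases the tetraketide thermally as an ester rather than hydrolytically as an acid.
- MeNHOMe·HCl and iPrMgCl convert 2 into N-methoxy-N-methylundec-10-enamide F3.
- Commercial 2,2,6-trimethyl-4H-1,3-dioxin-4-one is C-acetylated (LiHMDS, AcCl, THF, −78 °C) to 2,2-dimethyl-6-(2-oxopropyl)-4H-1,3-dioxin-4-one F4.
- The dianion of F4 (LDA, 2 equiv) is acylated by F3 to give 6-(2,4-dioxotetradec-13-en-1-yl)-2,2-dimethyl-4H-1,3-dioxin-4-one F5.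
- Heating F5 with BnOH in toluene at 110 °C expels acetone and gives the acylketene 3,5,7-trioxoheptadeca-1,16-dien-1-one F6.
- The alcohol traps F6 as benzyl 3,5,7-trioxoheptadec-16-enoate F7.
- Cs2CO3 and then HCl aromatise F7, and the fallback comes back at 7, which is methylated as in the second half of step 3.

**Step 8** is third. Pd/C may cleave the allylic C–O bond before the alkene is saturated.

The fallback sets out from 8 and 11 and never makes an allylic acetate.
- Hydroboration of 8 with Et2BH gives benzyl 2-[10-(diethylboranyl)decyl]-4,6-dimethoxybenzoate F8.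
- Boron–zinc exchange with Et2Zn gives bis{10-[2-(benzyloxycarbonyl)-3,5-dimethoxyphenyl]decyl}zinc F9.
- Catalytic asymmetric addition of F9 to aldehyde 11 uses Ti(OiPr)4 and (1S,2S)-N,N'-bis(trifluoromethylsulfonyl)cyclohexane-1,2-diamine (8 mol %) in toluene at −20 °C. The (1R,2R)-ligand gives S alcohols from Et2Zn and PhCHO, which maps onto the unwanted 11S here. The product is benzyl 2-[(11R)-11-hydroxy-14-oxopentadecyl]-4,6-dimethoxybenzoate F10.
- Ac2O, pyridine and DMAP give benzyl 2-[(11R)-11-acetoxy-14-oxopentadecyl]-4,6-dimethoxybenzoate F11.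
- H2 over Pd/C then only has to remove the benzyl group, and the fallback comes back at 15.

Further compounds
F1 | step 9 | 2-[(11R)-11-acetoxy-14-oxopentadecanoyl]-4,6-dimethoxybenzoic acid | COc1cc(OC)c(C(=O)O)c(C(=O)CCCCCCCCC[C@H](CCC(C)=O)OC(C)=O)c1
F2 | step 9 | 2-[(1S,11R)-11-acetoxy-1-hydroxy-14-oxopentadecyl]-4,6-dimethoxybenzoic acid | COc1cc(OC)c(C(=O)O)c([C@@H](O)CCCCCCCCC[C@H](CCC(C)=O)OC(C)=O)c1
F3 | step 2 | N-methoxy-N-methylundec-10-enamide | C=CCCCCCCCCC(=O)N(C)OC
F4 | step 2 | 2,2-dimethyl-6-(2-oxopropyl)-4H-1,3-dioxin-4-one | CC(=O)CC1=CC(=O)OC(C)(C)O1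
F5 | step 2 | 6-(2,4-dioxotetradec-13-en-1-yl)-2,2-dimethyl-4H-1,3-dioxin-4-one | C=CCCCCCCCCC(=O)CC(=O)CC1=CC(=O)OC(C)(C)O1
F6 | step 2 | 3,5,7-trioxoheptadeca-1,16-dien-1-one (acylketene) | C=CCCCCCCCCC(=O)CC(=O)CC(=O)C=C=O
F7 | step 2 | benzyl 3,5,7-trioxoheptadec-16-enoate | C=CCCCCCCCCC(=O)CC(=O)CC(=O)CC(=O)OCc1ccccc1
F8 | step 8 | benzyl 2-[10-(diethylboranyl)decyl]-4,6-dimethoxybenzoate | CCB(CC)CCCCCCCCCCc1cc(OC)cc(OC)c1C(=O)OCc1ccccc1
F9 | step 8 | bis{10-[2-(benzyloxycarbonyl)-3,5-dimethoxyphenyl]decyl}zinc | COc1cc(OC)c(C(=O)OCc2ccccc2)c(CCCCCCCCCC[Zn]CCCCCCCCCCc2cc(OC)cc(OC)c2C(=O)OCc2ccccc2)c1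
F10 | step 8 | benzyl 2-[(11R)-11-hydroxy-14-oxopentadecyl]-4,6-dimethoxybenzoate | COc1cc(OC)c(C(=O)OCc2ccccc2)c(CCCCCCCCCC[C@H](CCC(C)=O)O)c1
F11 | step 8 | benzyl 2-[(11R)-11-acetoxy-14-oxopentadecyl]-4,6-dimethoxybenzoate | COc1cc(OC)c(C(=O)OCc2ccccc2)c(CCCCCCCCCC[C@H](CCC(C)=O)OC(C)=O)c1
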